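Ring B (C5–C10) is read as a Diels–Alder adduct: C6 and C9 lie 1,4 across the C5–C10 ring fusion, so the diene C6=C5–C10=C9 is locked inside a ring-A-fused 2-pyrone that already carries C11 and the arene on C9, and an acrylimide supplies C7–C8(–C12). One enantioselective cycloaddition forms C6–C7 and C8–C9, sets C8 and quaternary C9, and leaves a temporary lactone bridge whose carbonyl carbon becomes the C9 methyl and whose oxygen marks C6. Reduction of the bridge and a reductive 1,3-transposition of the C6 allylic alcohol then move the alkene to C5=C6 and relay C6 to H-10. Formylation, sulfation and debenzylation finish.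

Key step: step 11

Remark (numbering): the bicyclic core is numbered C1–C10 (C1–C3 ring A methylenes, C4 the CMe2 carbon, C5 and C10 the ring fusion, C6–C9 the rest of ring B). C11 is the benzylic CH2 on C9, C12 the carbon on C8, C13 the one-carbon group on C9 that ends as methyl. Arene positions run from C1' (bonded to C11) to C6' (the carbon that carries the sulfate). Ar = 4,5-bis(benzyloxy)-2-(methoxymethoxy)phenyl. "Octalin" means this C1–C10 core.
Assumption: the target is drawn as the free hydrogen sulfate, so the last step ends with one equivalent of acid; sodium salt 26 is the form to store.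
Assumption: 3,4-bis(benzyloxy)phenol (1) is taken as a catalogue compound.
Remark: compounds 8, 10, 11 and 12 are racemic at a centre that is erased before the key step.

Step 1
Reactants: 1 3,4-bis(benzyloxy)phenol
Product: 2 4,5-bis(benzyloxy)-2-hydroxybenzaldehyde
Conditions: MgCl2, Et3N, (CH2O)n, MeCN, reflux
Reagents that add atoms: paraformaldehyde (as formaldehyde), C=O
Why: Magnesium-phenoxide-directed ortho-formylation (Casnati–Skattebøl reaction) should place the formyl group only ortho to the free OH and at the unhindered position rather than between OH and OBn; this carbon is the later C11.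

Step 2
Reactants: 2 4,5-bis(benzyloxy)-2-hydroxybenzaldehyde
Product: 3 4,5-bis(benzyloxy)-2-(methoxymethoxy)benzaldehyde
Conditions: MOMCl, i-Pr2NEt, CH2Cl2, 0 → 40 °C
Reagents that add atoms: chloromethyl methyl ether, COCCl
Why: O-alkylation of the phenoxide (Williamson-type acetal formation) masks the oxygen that will later carry the sulfate with a group that survives base, hydride and organolithium steps and later directs ortho-lithiation.

Step 3
Reactants: 3 4,5-bis(benzyloxy)-2-(methoxymethoxy)benzaldehyde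
Product: 4 [4,5-bis(benzyloxy)-2-(methoxymethoxy)phenyl]methanol
Conditions: NaBH4, MeOH/THF, 0 °C
Reagents that add atoms: none
Why: Borohydride reduction of the aryl aldehyde should give the benzylic alcohol without touching the ethers.

Step 4
Reactants: 4 [4,5-bis(benzyloxy)-2-(methoxymethoxy)phenyl]methanol
Product: 5 1,2-bis(benzyloxy)-4-(bromomethyl)-5-(methoxymethoxy)benzene
Conditions: CBr4, PPh3, CH2Cl2, 0 °C; used at once without storage
Reagents that add atoms: carbon tetrabromide, BrC(Br)(Br)Br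
Why: The Appel reaction converts the alcohol to the bromide under neutral conditions that spare the MOM acetal; the electron-rich benzylic bromide is used directly.

Step 5
Reactants: 6 2,2-dimethylcyclohexanone; 7 methyl bromoacetate
Product: 8 methyl 2-(3,3-dimethyl-2-oxocyclohexyl)acetate (racemic)
Conditions: LiN(i-Pr)2, THF, −78 °C; then 7, −78 → 0 °C
Reagents that add atoms: none
Why: Ketone enolate alkylation is regiochemically unambiguous because only one α-carbon (the future C10) is enolisable; it attaches C9 and C13.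

Step 6
Reactants: 8 methyl 2-(3,3-dimethyl-2-oxocyclohexyl)acetate
Product: 9 methyl 2-[3,3-dimethyl-2-(trifluoromethanesulfonyloxy)cyclohex-1-en-1-yl]acetate
Conditions: Tf2O, 2,6-di-tert-butyl-4-methylpyridine, CH2Cl2, 0 → 25 °C
Reagents that add atoms: trifluoromethanesulfonic anhydride, O=S(=O)(OS(=O)(=O)C(F)(F)F)C(F)(F)F
Why: O-sulfonylation of the only possible enol (enol triflate formation) should give the tetrasubstituted C5=C10 vinyl triflate and leave the ester alone.

Step 7
Reactants: 9 methyl 2-[3,3-dimethyl-2-(trifluoromethanesulfonyloxy)cyclohex-1-en-1-yl]acetate; 5 1,2-bis(benzyloxy)-4-(bromomethyl)-5-(methoxymethoxy)benzene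
Product: 10 methyl 3-Ar-2-[3,3-dimethyl-2-(trifluoromethanesulfonyloxy)cyclohex-1-en-1-yl]propanoate (racemic)
Conditions: LiN(i-Pr)2, THF/DMPU, −78 °C; then 5, −78 → −20 °C
Reagents that add atoms: none
Why: Ester enolate α-alkylation (SN2 on a reactive benzylic bromide) installs C11 and the arene on C9; the new stereocentre is erased in step 10.

Step 8
Reactants: 10 methyl 3-Ar-2-[3,3-dimethyl-2-(trifluoromethanesulfonyloxy)cyclohex-1-en-1-yl]propanoate
Product: 11 methyl 3-Ar-2-(2-formyl-3,3-dimethylcyclohex-1-en-1-yl)propanoate (racemic)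
Conditions: Pd(PPh3)4 (5 mol %), CO (3 atm), Bu3SnH (slow addition), LiCl, THF, 50 °C
Reagents that add atoms: carbon monoxide, [C-]#[O+]
Why: Palladium-catalysed reductive carbonylation of the vinyl triflate (oxidative addition, CO insertion, hydride transfer from tin) should introduce C6 as the aldehyde, as such hindered cyclohexenyl triflates are competent in palladium coupling.

Step 9
Reactants: 11 methyl 3-Ar-2-(2-formyl-3,3-dimethylcyclohex-1-en-1-yl)propanoate
Product: 12 3-Ar-2-(2-formyl-3,3-dimethylcyclohex-1-en-1-yl)propanoic acid (racemic)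
Conditions: LiOH, THF/MeOH/H2O, 40 °C; then 1 M HCl to pH 4, 0 °C
Reagents that add atoms: lithium hydroxide, [Li+].[OH-]
Why: Ester saponification should proceed without harm to the non-enolisable hindered enal, and brief cold acidification spares the MOM group.

Step 10
Reactants: 12 3-Ar-2-(2-formyl-3,3-dimethylcyclohex-1-en-1-yl)propanoic acid
Product: 13 4-(Ar-methyl)-8,8-dimethyl-5,6,7,8-tetrahydro-3H-isochromen-3-one (the 2-pyrone O–C6H=C5–C10=C9(CH2Ar)–C13(=O), ring A fused at C5–C10)
Conditions: Ac2O, NaOAc, 80 °C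
Reagents that add atoms: none
Why: Dehydrative enol-lactonisation (mixed anhydride captured by the oxygen of the vinylogously enolised aldehyde) should give the 2-pyrone, whose aromatic-type stabilisation drives the reaction and removes the C9 stereocentre.

Step 11
Reactants: 13 4-(Ar-methyl)-8,8-dimethyl-5,6,7,8-tetrahydro-3H-isochromen-3-one; 14 3-acryloyl-1,3-oxazolidin-2-one
Product: 15 (6R,8R,9S)-9-(Ar-methyl)-4,4-dimethyl-8-(2-oxo-1,3-oxazolidine-3-carbonyl)-5(10)-octalin-6,9-carbolactone (bridged lactone C13(=O)–O from C9 to C6, anti to the C8 acyl group; C5=C10 alkene)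
Conditions: [Cu((R,R)-t-Bu-box)](SbF6)2 (10 mol %; t-Bu-box = 2,2'-(propane-2,2-diyl)bis(4-tert-butyl-4,5-dihydro-1,3-oxazole)), CH2Cl2, 4 Å MS, 25 °C
Reagents that add atoms: none
Why: A normal-electron-demand, concerted but asynchronous [4+2] cycloaddition joins the pyrone diene C6=C5–C10=C9 to the copper-chelated s-cis acrylimide and forms C6–C7 and C8–C9 in one step; the closest known reactions are the divalent-copper bis(oxazoline)-catalysed Diels–Alder reactions of 14 with cyclic dienes and the thermal cycloadditions of 3-substituted 2-pyrones with acrylates. Ring B is closed as the cyclohexene of a 2-oxabicyclo[2.2.2]octenone by suprafacial–suprafacial addition, the pyrone lactone remaining as a temporary O–C13 bridge between C6 and C9. C8 is set by the ligand: the (R,R)-complex, mirror image of the (S,S)-complex whose known sense is 2S with cyclic dienes, exposes the α-Si face of the acrylimide and should give 8R. C9 and C6 then follow from the endo rule, which places the acyl group anti to the lactone bridge, that is C12 cis to C11 and trans to C13. The regiochemistry needed (CH2 terminus to C6, acyl-bearing carbon to C9) is the one expected for 3-substituted 2-pyrones and is reinforced because the C4 gem-dimethyl group screens both faces of C6 against the substituted end of the dienophile. The copper Lewis acid binds the bidentate imide in preference to the monodentate pyrone, so the diene stays electron-rich.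

Step 12
Reactants: 15 (6R,8R,9S)-9-(Ar-methyl)-4,4-dimethyl-8-(2-oxo-1,3-oxazolidine-3-carbonyl)-5(10)-octalin-6,9-carbolactone
Product: 16 (6R,8R,9S)-9-(Ar-methyl)-8-(hydroxymethyl)-4,4-dimethyl-5(10)-octalin-6,9-carbolactone
Conditions: NaBH4, THF/H2O, 0 → 25 °C
Reagents that add atoms: none
Why: Borohydride reduction of the N-acyl oxazolidinone (reductive imide cleavage) should give the C12 primary alcohol without epimerising C8, the less electrophilic bridged lactone being left intact.

Step 13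
Reactants: 16 (6R,8R,9S)-9-(Ar-methyl)-8-(hydroxymethyl)-4,4-dimethyl-5(10)-octalin-6,9-carbolactone
Product: 17 (6R,8R,9S)-lactol of 16 (C13 hemiacetal bridging C9 and the C6 oxygen, anomeric mixture)
Conditions: i-Bu2AlH (2.5 equiv), CH2Cl2, −78 °C; aq. KNaC4H4O6
Reagents that add atoms: none
Why: Partial reduction of the lactone to the lactol (the tetrahedral aluminate is stable at −78 °C) brings C13 to the aldehyde oxidation level.

Step 14
Reactants: 17 (6R,8R,9S)-lactol of 16
Product: 19 (6R,8R,9R)-9-(Ar-methyl)-8-(hydroxymethyl)-4,4,9-trimethyl-5(10)-octalin-6-ol, via hydrazone 18 (not isolated)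
Conditions: N2H4·H2O, KOH, diethylene glycol, 130 → 200 °C
Reagents that add atoms: none
Why: Wolff–Kishner reduction (Huang–Minlon procedure) acts on the ring-opened γ-hydroxy aldehyde form of the lactol, converting C13 into the C9 methyl through hydrazone 18 and freeing the C6 allylic alcohol, with no epimerisable centre next to the carbonyl because C9 is quaternary.

Step 15
Reactants: 19 (6R,8R,9R)-9-(Ar-methyl)-8-(hydroxymethyl)-4,4,9-trimethyl-5(10)-octalin-6-ol
Product: 22 1,2-bis(benzyloxy)-4-(methoxymethoxy)-5-{[(1R,2R,8aS)-1,2,5,5-tetramethyl-1,2,3,5,6,7,8,8a-octahydronaphthalen-1-yl]methyl}benzene (8R,9R,10S in core numbering; C5=C6 alkene), via bis(sulfonylhydrazine) 20 (not isolated), via bis(diazene) 21 (not isolated)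
Conditions: NBSH (2-nitrobenzenesulfonohydrazide), PPh3, DEAD, THF, −30 → 25 °C
Reagents that add atoms: none
Why: Mitsunobu displacement of both alcohols by NBSH (primary C12–OH first, then allylic C6–OH with inversion), loss of sulfinic acid to monoalkyl diazenes and loss of N2 (Myers deoxygenation and Myers reductive 1,3-transposition) should turn C12 into the C8 methyl and, by suprafacial retro-ene transfer of hydrogen from the α-oriented C6 diazene to C10, create the C5=C6 alkene and the 10S centre; the C12 oxygen is trans to C6–OH on ring B and cannot cyclise onto it.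

Step 16
Reactants: 22 1,2-bis(benzyloxy)-4-(methoxymethoxy)-5-{[(1R,2R,8aS)-1,2,5,5-tetramethyl-1,2,3,5,6,7,8,8a-octahydronaphthalen-1-yl]methyl}benzene
Product: 23 2,3-bis(benzyloxy)-6-(methoxymethoxy)-5-{[(1R,2R,8aS)-1,2,5,5-tetramethyl-1,2,3,5,6,7,8,8a-octahydronaphthalen-1-yl]methyl}benzaldehyde
Conditions: n-BuLi, TMEDA, THF, −78 → 0 °C; DMF, −78 → 25 °C; aq. NH4Cl
Reagents that add atoms: N,N-dimethylformamide, CN(C)C=O
Why: Directed ortho-metalation at C5', the only position flanked by two oxygen directing groups (OMOM and OBn), followed by formylation with DMF should install the aldehyde regioselectively.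

Step 17
Reactants: 23 2,3-bis(benzyloxy)-6-(methoxymethoxy)-5-{[(1R,2R,8aS)-1,2,5,5-tetramethyl-1,2,3,5,6,7,8,8a-octahydronaphthalen-1-yl]methyl}benzaldehyde
Product: 24 2,3-bis(benzyloxy)-6-hydroxy-5-{[(1R,2R,8aS)-1,2,5,5-tetramethyl-1,2,3,5,6,7,8,8a-octahydronaphthalen-1-yl]methyl}benzaldehyde
Conditions: 2 M HCl, MeOH/THF, 40 °C
Reagents that add atoms: none
Why: Acid-catalysed acetal cleavage removes the MOM group, which is especially labile ortho to the formyl group, while benzyl ethers and the trisubstituted alkene tolerate dilute acid.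

Step 18
Reactants: 24 2,3-bis(benzyloxy)-6-hydroxy-5-{[(1R,2R,8aS)-1,2,5,5-tetramethyl-1,2,3,5,6,7,8,8a-octahydronaphthalen-1-yl]methyl}benzaldehyde
Product: 25 sodium 3,4-bis(benzyloxy)-2-formyl-6-{[(1R,2R,8aS)-1,2,5,5-tetramethyl-1,2,3,5,6,7,8,8a-octahydronaphthalen-1-yl]methyl}phenyl sulfate
Conditions: SO3·pyridine (excess), pyridine, 60 °C; then aq. NaHCO3
Reagents that add atoms: sulfur trioxide–pyridine complex, [O-]S(=O)(=O)[n+]1ccccc1; sodium hydrogen carbonate, [Na+].OC([O-])=O
Why: O-sulfonation of the only free phenol with the SO3–amine complex should give the aryl sulfate monoester, isolated as its base-stable sodium salt.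

Step 19
Reactants: 25 sodium 3,4-bis(benzyloxy)-2-formyl-6-{[(1R,2R,8aS)-1,2,5,5-tetramethyl-1,2,3,5,6,7,8,8a-octahydronaphthalen-1-yl]methyl}phenyl sulfate
Product: 27 2-formyl-3,4-dihydroxy-6-{[(1R,2R,8aS)-1,2,5,5-tetramethyl-1,2,3,5,6,7,8,8a-octahydronaphthalen-1-yl]methyl}phenyl hydrogen sulfate (CNP0115595.2), via sodium salt 26 (not isolated)
Conditions: H2 (1 atm), Pd/C, EtOAc/MeOH, 25 °C, monitored; filter; then HCl (1.0 equiv, 0.1 M), 0 °C, C18 desalting, lyophilisation
Reagents that add atoms: none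
Why: Catalytic hydrogenolysis of the two benzyl ethers should free the catechol while the hindered trisubstituted alkene, the hydrogen-bonded aldehyde and the sulfate salt persist at 1 atm, and cold protonation of 26 gives the hydrogen sulfate.

Compound list
1 | 3,4-bis(benzyloxy)phenol | Oc1ccc(OCc2ccccc2)c(OCc2ccccc2)c1 | starting material
2 | 4,5-bis(benzyloxy)-2-hydroxybenzaldehyde | O=Cc1cc(OCc2ccccc2)c(OCc2ccccc2)cc1O | intermediate
3 | 4,5-bis(benzyloxy)-2-(methoxymethoxy)benzaldehyde | O=Cc1cc(OCc2ccccc2)c(OCc2ccccc2)cc1OCOC | intermediate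
4 | [4,5-bis(benzyloxy)-2-(methoxymethoxy)phenyl]methanol | OCc1cc(OCc2ccccc2)c(OCc2ccccc2)cc1OCOC | intermediate
5 | 1,2-bis(benzyloxy)-4-(bromomethyl)-5-(methoxymethoxy)benzene | BrCc1cc(OCc2ccccc2)c(OCc2ccccc2)cc1OCOC | intermediate
6 | 2,2-dimethylcyclohexanone | CC1(C)CCCCC1=O | starting material
7 | methyl bromoacetate | COC(=O)CBr | starting material
8 | methyl 2-(3,3-dimethyl-2-oxocyclohexyl)acetate (racemic) | COC(=O)CC1CCCC(C)(C)C1=O | intermediate
9 | methyl 2-[3,3-dimethyl-2-(trifluoromethanesulfonyloxy)cyclohex-1-en-1-yl]acetate | COC(=O)CC1=C(OS(=O)(=O)C(F)(F)F)C(C)(C)CCC1 | intermediate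
10 | methyl 3-Ar-2-[3,3-dimethyl-2-(trifluoromethanesulfonyloxy)cyclohex-1-en-1-yl]propanoate (racemic) | COC(=O)C(Cc1cc(OCc2ccccc2)c(OCc2ccccc2)cc1OCOC)C1=C(OS(=O)(=O)C(F)(F)F)C(C)(C)CCC1 | intermediate
11 | methyl 3-Ar-2-(2-formyl-3,3-dimethylcyclohex-1-en-1-yl)propanoate (racemic) | COC(=O)C(Cc1cc(OCc2ccccc2)c(OCc2ccccc2)cc1OCOC)C1=C(C=O)C(C)(C)CCC1 | intermediate
12 | 3-Ar-2-(2-formyl-3,3-dimethylcyclohex-1-en-1-yl)propanoic acid (racemic) | OC(=O)C(Cc1cc(OCc2ccccc2)c(OCc2ccccc2)cc1OCOC)C1=C(C=O)C(C)(C)CCC1 | intermediate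
13 | 4-(Ar-methyl)-8,8-dimethyl-5,6,7,8-tetrahydro-3H-isochromen-3-one | O=C1OC=C2C(C)(C)CCCC2=C1Cc1cc(OCc2ccccc2)c(OCc2ccccc2)cc1OCOC | intermediate
14 | 3-acryloyl-1,3-oxazolidin-2-one | C=CC(=O)N1CCOC1=O | starting material
15 | (6R,8R,9S)-9-(Ar-methyl)-4,4-dimethyl-8-(2-oxo-1,3-oxazolidine-3-carbonyl)-5(10)-octalin-6,9-carbolactone | O=C(N1CCOC1=O)[C@@H]2C[C@H]3OC(=O)[C@]2(Cc4cc(OCc5ccccc5)c(OCc5ccccc5)cc4OCOC)C6=C3C(C)(C)CCC6 | intermediate
16 | (6R,8R,9S)-9-(Ar-methyl)-8-(hydroxymethyl)-4,4-dimethyl-5(10)-octalin-6,9-carbolactone | OC[C@@H]1C[C@H]2OC(=O)[C@]1(Cc3cc(OCc4ccccc4)c(OCc4ccccc4)cc3OCOC)C5=C2C(C)(C)CCC5 | intermediate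
17 | (6R,8R,9S)-lactol of 16 (C13 hemiacetal, anomeric mixture) | OC[C@@H]1C[C@H]2OC(O)[C@]1(Cc3cc(OCc4ccccc4)c(OCc4ccccc4)cc3OCOC)C5=C2C(C)(C)CCC5 | intermediate
18 | (6R,8R,9S)-hydrazone of the ring-opened C13 aldehyde (C6–OH and C12–OH free) | OC[C@@H]1C[C@@H](O)C2=C(CCCC2(C)C)[C@]1(C=NN)Cc1cc(OCc3ccccc3)c(OCc3ccccc3)cc1OCOC | intermediate
19 | (6R,8R,9R)-9-(Ar-methyl)-8-(hydroxymethyl)-4,4,9-trimethyl-5(10)-octalin-6-ol | OC[C@@H]1C[C@@H](O)C2=C(CCCC2(C)C)[C@]1(C)Cc1cc(OCc3ccccc3)c(OCc3ccccc3)cc1OCOC | intermediate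
20 | (6S,8R,9R)-bis[N-(2-nitrobenzenesulfonyl)hydrazine] at C6 and C12 | NN(C[C@@H]1C[C@H](N(N)S(=O)(=O)c3ccccc3[N+](=O)[O-])C2=C(CCCC2(C)C)[C@]1(C)Cc1cc(OCc3ccccc3)c(OCc3ccccc3)cc1OCOC)S(=O)(=O)c1ccccc1[N+](=O)[O-] | intermediate
21 | (6S,8R,9R)-bis(diazene) at C6 and C12 | N=NC[C@@H]1C[C@H](N=N)C2=C(CCCC2(C)C)[C@]1(C)Cc1cc(OCc3ccccc3)c(OCc3ccccc3)cc1OCOC | intermediate
22 | 1,2-bis(benzyloxy)-4-(methoxymethoxy)-5-{[(1R,2R,8aS)-1,2,5,5-tetramethyl-1,2,3,5,6,7,8,8a-octahydronaphthalen-1-yl]methyl}benzene | C[C@@H]1CC=C2[C@@H](CCCC2(C)C)[C@]1(C)Cc1cc(OCc3ccccc3)c(OCc3ccccc3)cc1OCOC | intermediate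
23 | 2,3-bis(benzyloxy)-6-(methoxymethoxy)-5-{[(1R,2R,8aS)-1,2,5,5-tetramethyl-1,2,3,5,6,7,8,8a-octahydronaphthalen-1-yl]methyl}benzaldehyde | C[C@@H]1CC=C2[C@@H](CCCC2(C)C)[C@]1(C)Cc1cc(OCc3ccccc3)c(OCc3ccccc3)c(C=O)c1OCOC | intermediate
24 | 2,3-bis(benzyloxy)-6-hydroxy-5-{[(1R,2R,8aS)-1,2,5,5-tetramethyl-1,2,3,5,6,7,8,8a-octahydronaphthalen-1-yl]methyl}benzaldehyde | C[C@@H]1CC=C2[C@@H](CCCC2(C)C)[C@]1(C)Cc1cc(OCc3ccccc3)c(OCc3ccccc3)c(C=O)c1O | intermediate
25 | sodium 3,4-bis(benzyloxy)-2-formyl-6-{[(1R,2R,8aS)-1,2,5,5-tetramethyl-1,2,3,5,6,7,8,8a-octahydronaphthalen-1-yl]methyl}phenyl sulfate | C[C@@H]1CC=C2[C@@H](CCCC2(C)C)[C@]1(C)Cc1cc(OCc3ccccc3)c(OCc3ccccc3)c(C=O)c1OS(=O)(=O)[O-].[Na+] | intermediate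
26 | sodium 2-formyl-3,4-dihydroxy-6-{[(1R,2R,8aS)-1,2,5,5-tetramethyl-1,2,3,5,6,7,8,8a-octahydronaphthalen-1-yl]methyl}phenyl sulfate | C[C@@H]1CC=C2[C@@H](CCCC2(C)C)[C@]1(C)Cc1cc(O)c(O)c(C=O)c1OS(=O)(=O)[O-].[Na+] | intermediate
27 | 2-formyl-3,4-dihydroxy-6-{[(1R,2R,8aS)-1,2,5,5-tetramethyl-1,2,3,5,6,7,8,8a-octahydronaphthalen-1-yl]methyl}phenyl hydrogen sulfate (CNP0115595.2) | C[C@@H]1CC=C2[C@@H](CCCC2(C)C)[C@]1(C)Cc1cc(O)c(O)c(C=O)c1OS(=O)(=O)O | target

Total step count: 19. Longest linear sequence: 17 steps (steps 1–4, then 7–19); the ring-A branch (steps 5–6) joins at step 7.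

Steps most likely to fail

Step 11. The copper-bound dienophile is strongly polarised and may bond first through its CH2 end at the nucleophilic C9 terminus (wrong orientation), or the pyrone may be too weak a diene for catalyst turnover. The fallback sets out from 13. Pyrone 13 is heated without any Lewis acid (toluene, 90 °C, BHT, or 12 kbar at 25 °C) with (S)-3-acryloyl-4-benzyl-1,3-oxazolidin-2-one, so that orientation is governed by the frontier orbitals alone, as in thermal pyrone–acrylate cycloadditions. Facial selectivity is then low, so the two endo diastereomers are separated by chromatography or crystallisation. The 6R,8R,9S isomer, (S)-4-benzyl-oxazolidinone imide F1, is cleaved with NaBH4 in THF/H2O to give 16, where the route is rejoined.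

Step 15. Mitsunobu displacement at the hindered C6 carbinol may be slower than decomposition of the hydrazide reagent, or activation of C6–OH before C12–OH may open an intramolecular alkylation path. The fallback sets out from 19 and treats the two alcohols separately. Selective sulfonylation of the primary alcohol (TsCl, pyridine, 0 °C) gives monotosylate F2, and hydride displacement (LiEt3BH, THF) gives allylic alcohol F3 with the C8 methyl in place. Formylation with retention (acetic formic anhydride, pyridine) gives β-formate F4. Pd(OAc)2/n-Bu3P in THF at 40 °C then effects the palladium-catalysed formate reduction: zerovalent palladium ionises anti to the formate, CO2 is lost, and hydride passes from palladium to the more substituted terminus C10 on the α face. This gives the C5=C6 alkene with 10S configuration, that is 22.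

Step 19. Hydrogenolysis may over-reduce the formyl group or the alkene, and the sulfate may be lost if acid is present while other manipulations remain. The fallback sets out from 24 and removes the benzyl groups before the sulfate is introduced. BCl3 with pentamethylbenzene (CH2Cl2, −78 °C) gives triol F5. t-Bu2Si(OTf)2 with 2,6-lutidine ties the catechol as cyclic silylene F6 and leaves only the C6' hydroxyl free. SO3·pyridine followed by NaHCO3 gives silylene sulfate F7. HF·pyridine buffered with pyridine (THF, 0 °C), then NaHCO3, returns sodium salt 26, which is protonated as in step 19 to give 27.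

Further compounds
F1 | step 11 | (6R,8R,9S)-9-(Ar-methyl)-8-[(4S)-4-benzyl-2-oxo-1,3-oxazolidine-3-carbonyl]-4,4-dimethyl-5(10)-octalin-6,9-carbolactone | O=C(N1[C@@H](Cc2ccccc2)COC1=O)[C@@H]3C[C@H]4OC(=O)[C@]3(Cc5cc(OCc6ccccc6)c(OCc6ccccc6)cc5OCOC)C7=C4C(C)(C)CCC7
F2 | step 15 | (6R,8R,9R)-9-(Ar-methyl)-6-hydroxy-4,4,9-trimethyl-5(10)-octalin-8-ylmethyl 4-methylbenzenesulfonate | Cc1ccc(cc1)S(=O)(=O)OC[C@@H]1C[C@@H](O)C2=C(CCCC2(C)C)[C@]1(C)Cc1cc(OCc3ccccc3)c(OCc3ccccc3)cc1OCOC
F3 | step 15 | (6R,8R,9R)-9-(Ar-methyl)-4,4,8,9-tetramethyl-5(10)-octalin-6-ol | C[C@@H]1C[C@@H](O)C2=C(CCCC2(C)C)[C@]1(C)Cc1cc(OCc3ccccc3)c(OCc3ccccc3)cc1OCOC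
F4 | step 15 | (6R,8R,9R)-9-(Ar-methyl)-4,4,8,9-tetramethyl-5(10)-octalin-6-yl formate | C[C@@H]1C[C@@H](OC=O)C2=C(CCCC2(C)C)[C@]1(C)Cc1cc(OCc3ccccc3)c(OCc3ccccc3)cc1OCOC
F5 | step 19 | 2,3,6-trihydroxy-5-{[(1R,2R,8aS)-1,2,5,5-tetramethyl-1,2,3,5,6,7,8,8a-octahydronaphthalen-1-yl]methyl}benzaldehyde | C[C@@H]1CC=C2[C@@H](CCCC2(C)C)[C@]1(C)Cc1cc(O)c(O)c(C=O)c1O
F6 | step 19 | catechol di-tert-butylsilylene of F5 (C6' hydroxyl free) | C[C@@H]1CC=C2[C@@H](CCCC2(C)C)[C@]1(C)Cc1cc3O[Si](C(C)(C)C)(C(C)(C)C)Oc3c(C=O)c1O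
F7 | step 19 | sodium sulfate of F6 at the C6' oxygen | C[C@@H]1CC=C2[C@@H](CCCC2(C)C)[C@]1(C)Cc1cc3O[Si](C(C)(C)C)(C(C)(C)C)Oc3c(C=O)c1OS(=O)(=O)[O-].[Na+]
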